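(The data stem from a simulated flask with constants of no real substance; noise was put on by code.)

- The time of reading told me little by itself, so I counted turnovers: how many substrate lifetimes fit into that time.

| setting | ochre | red | amber | Thursday's | Tuesday's | Sunday's | Friday's |
|---|---|---|---|---|---|---|---|
| substrate | 0.050 M | 0.034 M | 0.075 M | 0.050 M | 0.050 M | 0.050 M | 0.050 M |
| reagent | 0.20 M | 0.20 M | 0.20 M | 0.200 M (fed, over 5.00 min) | 0.200 M | 0.200 M | 0.200 M |
| remark | run made earlier | run made earlier | run made earlier | a stirred flask in which reagent is dosed at a steady rate over 5.00 min without added volume, worked up at 5.0 min | everything together in a closed stirred flask, run for 5.0 min | one stirred flow tank at steady state, fed with the mixture as stated, mean residence time 5.0 min | a single well-mixed tank run continuously and read at steady state, 50.0 min in it on average |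
| time |  |  |  | 5.0 min | 5.0 min |  |  |

| run | time / min | intermediate / % | target / % | substrate / % |
|---|---|---|---|---|
| ochre | 0.417 | 9.3 | 0 | 89.9 |
| ochre | 0.833 | 18.6 | 1.7 | 80.1 |
| ochre | 1.33 | 26.9 | 0.5 | 71.0 |
| ochre | 1.50 | 29.5 | 1.8 | 68.5 |
| ochre | 2.00 | 36.9 | 2.9 | 60.3 |
| ochre | 2.50 | 39.1 | 3.8 | 50.7 |
| ochre | 3.00 | 46.4 | 6.3 | 44.9 |
| red | 0.333 | 7.2 | 0 | 94.0 |
| red | 0.500 | 11.1 | 0.2 | 87.1 |
| red | 0.667 | 16.1 | 0 | 85.7 |
| red | 1.00 | 24.2 | 0.4 | 77.6 |
| red | 1.50 | 29.7 | 1.6 | 67.3 |
| red | 2.50 | 41.5 | 4.0 | 51.9 |
| red | 4.00 | 52.6 | 8.8 | 35.7 |
| amber | 0.200 | 5.1 | 0 | 95.2 |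
| amber | 0.667 | 16.0 | 1.6 | 83.9 |
| amber | 1.00 | 20.2 | 0 | 77.7 |
| amber | 1.50 | 28.4 | 1.3 | 69.3 |
| amber | 2.50 | 39.8 | 3.5 | 53.2 |
| amber | 3.00 | 44.4 | 5.0 | 48.1 |
| amber | 4.00 | 49.3 | 10.1 | 37.1 |

(readings scatter by 1 percentage point)

- the set-up with the highest amount of intermediate at the outlet or at the end, in percent of the substrate put in ("none" if the first two lie within 2 percentage points) (Thursday's / Tuesday's / Sunday's / Friday's / none)
- amount of intermediate at the outlet or at the end, in percent of the substrate put in, Thursday's
- amount of intermediate at the outlet or at the end, in percent of the substrate put in, Tuesday's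
- amount of intermediate at the outlet or at the end, in percent of the substrate put in, Sunday's
- amount of intermediate at the outlet or at the end, in percent of the substrate put in, Friday's

- the stated concentrations are those of everything mixed, before any reaction; amounts are the same in each set-up
- what was read earlier has a scatter of 1 percentage point, one standard deviation
- the feed brings no volume worth counting
- the earlier runs were made in a closed, stirred flask
- a reading or a percentage of target counts all its forms, free or not
- a reading of substrate is of its free form alone

- I first asked which numbers had to be known well, starting with the loading. Amber held 2.21 times red's substrate, yet their substrate readings at 4.00 min differ by 1.4 percentage points, about the scatter, so loading mattered little to the substrate's decay in these runs.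
- That gap shifts a count over 5.0 min by 0.0481, and with first-order decay in a closed flask the substrate left shifts by that fraction of itself, so the substrate rate was good enough.
- Intermediate loss counted for Friday's tank, whose mean residence time is ten times Sunday's, but the readings stop by 4.00 min.
- [reagent] began at 0.20 M in each run, so the order in reagent stayed unread, and that touches Thursday's.
- Treating the decay as pseudo-first-order, I read 0.257 min⁻¹, so the turnover count, rate constant times time, was 1.29 for Tuesday's and Sunday's and 12.9 for Friday's.
- Red's last reading, taking the intermediate's mean age as half the time, gave a loss of 0.100 min⁻¹.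
- Assuming first order in reagent, Thursday's steady feed gave a count of 0.645. I reckoned Thursday's 41.4%, Tuesday's 54.0%, Sunday's 37.5% and Friday's 15.4%.
- The forecast, above mine, gave 43%, 56%, 40% and 20% in the same order, chose Tuesday's, and said of Friday's: “It could be higher if rates fall with reagent consumed”.
- The flasks gave 38.8%, 54.1%, 37.1% and 27.9% in that order, so Tuesday's led.

    substrate + reagent ⇌ intermediate (K = 128 M⁻¹, k = 0.0219 M⁻¹ s⁻¹)
    substrate + target ⇌ idle adduct, settled at all times (K = 74.3 M⁻¹)
    2 substrate → homo dimer (k = 1.36 × 10⁻⁴ M⁻¹ s⁻¹)
    intermediate ⇌ target + by-product (K = 0.0810 M, k = 0.00106 s⁻¹)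

- Friday's stood 12 points above my figure, and Tuesday's flask left for 50.0 min held 27.4% intermediate. Tuesday's count of 1.29 implied 27.5% substrate left, and Tuesday's flask held 28.2% at 5.00 min. The same charge stopped at 2.0 min had a count of 0.514, which implied 59.8%, and that stopped flask held 59.6%.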